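**Retrosynthetic overview**

1. The target arises by loss of CO2 from an allyl 2-(3,4-dihydroxyphenyl)-3,4-dioxochromane-2-carboxylate. This is cut between C2 of ring C and C1' of ring B into catechol (oxidised in the cell to o-benzoquinone) and allyl 3,5-dihydroxy-6,7,8-trimethoxy-4-oxo-4H-chromene-2-carboxylate: two electron-rich carbons joined by anodic polarity reversal of the catechol.
2. Enabling feature: in ring C the O3–C3=C2 enol next to the C4 ketone (the enol of a chromane-3,4-dione) makes C2 a carbon nucleophile, and ring A has no C–H (C5 to C8 all carry oxygen), so C2 is the only one. Ring B is a catechol, the reduced form of o-benzoquinone, whose C4 (para to one oxygen, meta to the other) is a Michael acceptor and becomes C1' of a 3',4'-dihydroxyphenyl group.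
3. The ester on C2 is a temporary activating and blocking group: it lowers the enol pKa, keeps the adduct as a non-enolisable 3,4-dione (no flavonol is present while oxidant is present) and leaves as CO2 in the last step, which unveils the 3-hydroxy-4-pyranone.
4. Chromone ester ⇒ o-hydroxyaryl methoxymethyl ketone + diallyl oxalate (Claisen, cyclodehydration, then cleavage of 3- and 5-OMe); ketone ⇒ pentamethoxybenzene + methoxyacetyl chloride; pentamethoxybenzene ⇒ 2,6-dimethoxy-1,4-benzoquinone (Thiele–Winter).
5. Ring order: ring A comes from the quinone (steps 1–2), ring C is closed in step 4, ring B is attached intact in step 6; the key step closes no ring.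

Key step: step 6

Remark: the target is achiral (no stereocentre), so no enantiocontrol is needed; the only stereocentre on the route, C2 of 14, is formed as a racemate and is destroyed in step 7.

**Route**

Step 1
Reactants: 1 2,6-dimethoxy-1,4-benzoquinone
Product: 2 3,5-dimethoxybenzene-1,2,4-triyl triacetate
Conditions: Ac2O, conc. H2SO4 (cat.), rt → 40 °C
Reagents that add atoms: acetic anhydride CC(=O)OC(C)=O
Why: Thiele–Winter acetoxylation: acid-catalysed conjugate addition of acetate to one of the two equivalent unsubstituted ring carbons of the quinone, enolisation and O-acetylation should install the fifth ring oxygen and give the arene at the hydroquinone oxidation level.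

Step 2
Reactants: 2 3,5-dimethoxybenzene-1,2,4-triyl triacetate
Product: 4 pentamethoxybenzene, via triol 3 (not isolated)
Conditions: Me2SO4, aq. NaOH, MeOH, Na2S2O4 (cat.), N2, 0 °C → 60 °C
Reagents that add atoms: dimethyl sulfate COS(=O)(=O)OC
Why: One-pot saponification of the three aryl acetates and Williamson O-methylation of the phenoxides should give the pentamethyl ether, while dithionite and exclusion of air keep the oxidation-prone hydroxyquinol 3 from reverting to a quinone.

Step 3
Reactants: 4 pentamethoxybenzene; 5 methoxyacetyl chloride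
Product: 7 1-(2-hydroxy-3,4,5,6-tetramethoxyphenyl)-2-methoxyethan-1-one, via pentamethoxyphenyl ketone 6 (not isolated)
Conditions: AlCl3 (2.5 equiv), CH2Cl2, 0 °C → rt; aqueous work-up
Reagents that add atoms: none
Why: Friedel–Crafts acylation at the only ring C–H of the very electron-rich arene gives ketone 6, whose AlCl3 chelate should lose one of the two equivalent ortho methyl ethers (chelation-assisted ortho-demethylation) to give the hydrogen-bonded o-hydroxy ketone, the aliphatic methyl ether not being chelation-activated.

Step 4
Reactants: 7 1-(2-hydroxy-3,4,5,6-tetramethoxyphenyl)-2-methoxyethan-1-one; 8 diallyl oxalate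
Product: 10 allyl 3,5,6,7,8-pentamethoxy-4-oxo-4H-chromene-2-carboxylate, via dioxo ester 9 (not isolated)
Conditions: NaH (3.5 equiv), THF, 0 °C → 60 °C; then AcOH, H2SO4 (cat.), 80 °C
Reagents that add atoms: none
Why: Crossed Claisen condensation of the ketone α-carbon (as phenoxide–enolate dianion) with the non-enolisable oxalate, followed by acid cyclodehydration in which the phenol oxygen attacks the α-keto ester carbonyl (6-exo-trig, then loss of water), is the classical chromone-2-carboxylate synthesis and closes ring C.

Step 5
Reactants: 10 allyl 3,5,6,7,8-pentamethoxy-4-oxo-4H-chromene-2-carboxylate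
Product: 11 allyl 3,5-dihydroxy-6,7,8-trimethoxy-4-oxo-4H-chromene-2-carboxylate
Conditions: BCl3 (5 equiv), CH2Cl2, −78 °C → 0 °C; aqueous work-up
Reagents that add atoms: none
Why: Chelation-controlled ether cleavage with BCl3 should remove only the two methyl groups whose oxygens sit next to a carbonyl (5-OMe peri to C4=O; 3-OMe between C4=O and the ester C=O), as in the BCl3 demethylation of o-methoxyaryl ketones and o-methoxybenzoates, while the 6-, 7- and 8-methoxy groups and the ester should remain.

Step 6
Reactants: 11 allyl 3,5-dihydroxy-6,7,8-trimethoxy-4-oxo-4H-chromene-2-carboxylate; 12 catechol (1.05 equiv)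
Product: 14 allyl 2-(3,4-dihydroxyphenyl)-5-hydroxy-6,7,8-trimethoxy-3,4-dioxochromane-2-carboxylate (racemic), via o-benzoquinone 13 (not isolated)
Conditions: divided cell, graphite-rod anode, Pt cathode, controlled potential at the first catechol wave (ca. +0.3 V vs SCE), 2.1 F per mol of 12, 0.2 M NaOAc/AcOH buffer pH 6–MeCN (3:1), N2, 20 °C; then aq. Na2S2O4, pH 3, EtOAc
Reagents that add atoms: none
Why: Proposed new method: at this potential only catechol 12 should be oxidised (2 e−, 2 H+) to o-benzoquinone 13, whose C4 is attacked in a Michael (1,4) addition by C2 of the enolate of 11 (O3–C3=C2, the enolate of an α-aryloxy β-keto ester held in the pyranone ring, with the C2 carbanion character known from C2-oxygenation and halogenation of 3-hydroxyflavonates); tautomerisation of the adduct restores the aromatic catechol and leaves ring C as a 3,4-dione (EC sequence). The closest known reaction type is the anodic or laccase/O2 α-arylation of 4-hydroxycoumarins, barbiturates and α-substituted cyclic β-dicarbonyl compounds by o-benzoquinones generated in situ, together with the amine-catalysed α-arylation of cyclic β-keto esters with quinones, all of which build aryl-bearing quaternary carbons; new is the C2 carbon of a 3-hydroxy-4-pyranone as the donor. No ring is closed, and the new stereocentre C2 is formed without control (racemic), which is of no consequence because step 7 destroys it. Site selectivity on the donor is secured by the fully substituted A ring (no aromatic C–H), so that C2 is the only carbon nucleophile, and C- over O-attack by the irreversible re-aromatisation of the C-adduct; on the quinone the hindered enolate should take the remote C4, which gives the 3,4-dihydroxyphenyl pattern. Chemoselectivity against further oxidation is secured by the ester on C2: 14 cannot tautomerise to the easily oxidised flavonol, its catechol is insulated from O3 by an sp3 carbon that bears three acceptor groups and should therefore be harder to oxidise than 12, and neither quinone-methide formation nor furan closure by a 3-OH (the usual second oxidation of such adducts) is open to it.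

Step 7
Reactants: 14 allyl 2-(3,4-dihydroxyphenyl)-5-hydroxy-6,7,8-trimethoxy-3,4-dioxochromane-2-carboxylate (racemic)
Product: 16 3,5,3',4'-tetrahydroxy-6,7,8-trimethoxyflavone, via β-keto acid 15 (not isolated)
Conditions: Pd(PPh3)4 (5 mol%), HCO2H, Et3N, THF, N2, rt → 40 °C
Reagents that add atoms: none
Why: Tsuji-type Pd(0) deallylation–decarboxylation of an allyl β-keto ester: oxidative addition gives π-allylpalladium and β-keto carboxylate 15, formate reduces the allyl unit to propene, and loss of CO2 gives the C3 enolate whose protonation should restore the aromatic 3-hydroxy-4-pyranone and erase the C2 stereocentre.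

**Compound list**

1 | 2,6-dimethoxy-1,4-benzoquinone | COC1=CC(=O)C=C(OC)C1=O | starting material
2 | 3,5-dimethoxybenzene-1,2,4-triyl triacetate | CC(=O)Oc1cc(OC)c(OC(C)=O)c(OC)c1OC(C)=O | intermediate
3 | 3,5-dimethoxybenzene-1,2,4-triol (not isolated) | COc1cc(O)c(O)c(OC)c1O | intermediate
4 | pentamethoxybenzene | COc1cc(OC)c(OC)c(OC)c1OC | intermediate
5 | methoxyacetyl chloride | COCC(Cl)=O | starting material
6 | 2-methoxy-1-(pentamethoxyphenyl)ethan-1-one (not isolated) | COCC(=O)c1c(OC)c(OC)c(OC)c(OC)c1OC | intermediate
7 | 1-(2-hydroxy-3,4,5,6-tetramethoxyphenyl)-2-methoxyethan-1-one | COCC(=O)c1c(O)c(OC)c(OC)c(OC)c1OC | intermediate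
8 | diallyl oxalate | C=CCOC(=O)C(=O)OCC=C | starting material
9 | allyl 4-(2-hydroxy-3,4,5,6-tetramethoxyphenyl)-3-methoxy-2,4-dioxobutanoate (not isolated) | C=CCOC(=O)C(=O)C(OC)C(=O)c1c(O)c(OC)c(OC)c(OC)c1OC | intermediate
10 | allyl 3,5,6,7,8-pentamethoxy-4-oxo-4H-chromene-2-carboxylate | C=CCOC(=O)c1oc2c(OC)c(OC)c(OC)c(OC)c2c(=O)c1OC | intermediate
11 | allyl 3,5-dihydroxy-6,7,8-trimethoxy-4-oxo-4H-chromene-2-carboxylate | C=CCOC(=O)c1oc2c(OC)c(OC)c(OC)c(O)c2c(=O)c1O | intermediate
12 | catechol | Oc1ccccc1O | starting material
13 | o-benzoquinone (not isolated) | O=C1C=CC=CC1=O | intermediate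
14 | allyl 2-(3,4-dihydroxyphenyl)-5-hydroxy-6,7,8-trimethoxy-3,4-dioxochromane-2-carboxylate (racemic) | C=CCOC(=O)C1(c2ccc(O)c(O)c2)Oc2c(OC)c(OC)c(OC)c(O)c2C(=O)C1=O | intermediate
15 | 2-(3,4-dihydroxyphenyl)-5-hydroxy-6,7,8-trimethoxy-3,4-dioxochromane-2-carboxylic acid (racemic, not isolated) | O=C(O)C1(c2ccc(O)c(O)c2)Oc2c(OC)c(OC)c(OC)c(O)c2C(=O)C1=O | intermediate
16 | 3,5,3',4'-tetrahydroxy-6,7,8-trimethoxyflavone | COc1c(OC)c(O)c2c(=O)c(O)c(-c3ccc(O)c(O)c3)oc2c1OC | target

**Step count and risks**

Total step count: 7. Longest linear sequence: 7 steps (1 → 2 → 4 → 7 → 10 → 11 → 14 → 16).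

Steps most likely to fail:

Step 6 (proposed method). Carbon–carbon bond formation at the hindered, ester-bearing C2 of the enolate may be too slow, so that the electrogenerated quinone is consumed by coupling with catechol or by hydration; attack may also occur through O3, or the dione product may suffer hydroxide-induced ring contraction during a long electrolysis. The fallback uses known chemistry, sets out from 7 and returns at 16. Steglich esterification of the phenol of 7 with 3,4-bis(benzyloxy)benzoic acid (EDC, DMAP, CH2Cl2) should give 2-(2-methoxyacetyl)-3,4,5,6-tetramethoxyphenyl 3,4-bis(benzyloxy)benzoate F1. Baker–Venkataraman rearrangement (LiHMDS, THF, −78 → 0 °C) should give 1-[3,4-bis(benzyloxy)phenyl]-3-(2-hydroxy-3,4,5,6-tetramethoxyphenyl)-2-methoxypropane-1,3-dione F2. Cyclodehydration (AcOH, cat. H2SO4, 80 °C) should give 2-[3,4-bis(benzyloxy)phenyl]-3,5,6,7,8-pentamethoxy-4H-chromen-4-one F3. Hydrogenolysis (H2, Pd/C, EtOAc–MeOH) should give 2-(3,4-dihydroxyphenyl)-3,5,6,7,8-pentamethoxy-4H-chromen-4-one F4. Chelation-controlled cleavage of the 3- and 5-methyl ethers (AlBr3, MeCN, 0 °C → rt) should then give 16.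

Step 5. The Lewis acid may also remove the allyl ester or the 6-methyl ether next to the freed 5-OH, or cleavage of the 3-methyl ether may stay incomplete. The fallback sets out from 10 and returns at 11. Exhaustive chelation-controlled cleavage with AlBr3 in MeCN, accepting loss of the allyl group, should give 3,5-dihydroxy-6,7,8-trimethoxy-4-oxo-4H-chromene-2-carboxylic acid F5. Fischer esterification with allyl alcohol (cat. H2SO4, 70 °C) should return 11.

Step 7. The π-allylpalladium intermediate may be captured by the catechol or by the flavonol enolate (O- or C-allylation), or the amine base may open the 1,2-dione before the ester is cleaved. The fallback sets out from 14 and returns at 16: acid-catalysed ester hydrolysis and thermal decarboxylation of the β-keto acid 15 (2 M HCl, AcOH–H2O, 80 °C), the classical ketonic cleavage of β-keto esters, without palladium or base. No further compound is made (F0).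

**Further compounds**

F1 | step 6 | 2-(2-methoxyacetyl)-3,4,5,6-tetramethoxyphenyl 3,4-bis(benzyloxy)benzoate | COCC(=O)c1c(OC(=O)c2ccc(OCc3ccccc3)c(OCc3ccccc3)c2)c(OC)c(OC)c(OC)c1OC
F2 | step 6 | 1-[3,4-bis(benzyloxy)phenyl]-3-(2-hydroxy-3,4,5,6-tetramethoxyphenyl)-2-methoxypropane-1,3-dione | COC(C(=O)c1ccc(OCc2ccccc2)c(OCc2ccccc2)c1)C(=O)c1c(O)c(OC)c(OC)c(OC)c1OC
F3 | step 6 | 2-[3,4-bis(benzyloxy)phenyl]-3,5,6,7,8-pentamethoxy-4H-chromen-4-one | COc1c(-c2ccc(OCc3ccccc3)c(OCc3ccccc3)c2)oc2c(OC)c(OC)c(OC)c(OC)c2c1=O
F4 | step 6 | 2-(3,4-dihydroxyphenyl)-3,5,6,7,8-pentamethoxy-4H-chromen-4-one | COc1c(-c2ccc(O)c(O)c2)oc2c(OC)c(OC)c(OC)c(OC)c2c1=O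
F5 | step 5 | 3,5-dihydroxy-6,7,8-trimethoxy-4-oxo-4H-chromene-2-carboxylic acid | O=C(O)c1oc2c(OC)c(OC)c(OC)c(O)c2c(=O)c1O
F0 | step 7 | none | none
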